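**Retrosynthetic overview**

- The strategy rests on ring B. Its C2 (the carbon carrying the free OH) lies between C1 (O-aryl) and C3 (OMe), so C1–C2–C3 is the CH2–C(=O)–CH2 backbone of a 1-aryloxy-3-methoxyacetone. C4(H)–C5(CH2CH2CH2OH)–C6(H) is a symmetric 2-substituted malondialdehyde unit, available as the cyclic enol ether 3,4-dihydro-2H-pyran-5-carbaldehyde, whose ring oxygen is the side-chain OH.
- Last disconnection: the C1–C6 and C3–C4 bonds of ring B, made together in a base-mediated [3+3] benzannulation of ketone 5 with aldehyde 8 that opens the pyran.
- Ketone 5 comes from 4-propylsyringol by epoxide opening (aryl O–CH2 bond made by alkylation, not arylation) and oxidation. Aldehyde 8 comes from dihydropyran by formylation.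
- Ring order: ring A is bought intact, its oxygen is first tied to an sp3 carbon, and ring B is built last around that carbon. There are no protecting groups and no stereocentres to set.

Key step: step 5

Remark on the chemistry: 3 and 4 are racemic. Intermediates 9 and 10 are drawn without configuration because their sp3 centres and the enal geometry of 9 form as mixtures and are erased on aromatisation.

**Route**

Step 1
Reactants: 1 4-allyl-2,6-dimethoxyphenol
Product: 2 2,6-dimethoxy-4-propylphenol
Conditions: H2 (1 atm), 10% Pd/C, EtOH, rt
Reagents that add atoms: none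
Why: Heterogeneous catalytic hydrogenation should saturate the terminal allyl C=C at room temperature without touching the arene, the aryl methyl ethers or the phenol.

Step 2
Reactants: 2 2,6-dimethoxy-4-propylphenol; 3 glycidyl methyl ether (racemic)
Product: 4 1-(2,6-dimethoxy-4-propylphenoxy)-3-methoxypropan-2-ol (racemic)
Conditions: 3 (1.3 equiv), K2CO3 (0.2 equiv), DMF, 90 °C
Reagents that add atoms: none
Why: Base-catalysed SN2 opening of the monosubstituted epoxide by the phenoxide of 2 should occur at the unhindered terminal CH2, so the crowded aryl–O bond is made to an sp3 carbon; the new carbinol centre is racemic and is removed in step 3.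

Step 3
Reactants: 4 1-(2,6-dimethoxy-4-propylphenoxy)-3-methoxypropan-2-ol
Product: 5 1-(2,6-dimethoxy-4-propylphenoxy)-3-methoxypropan-2-one
Conditions: Dess–Martin periodinane (1.3 equiv), CH2Cl2, 0 °C to rt
Reagents that add atoms: none
Why: Dess–Martin oxidation of the secondary alcohol should give the ketone under near-neutral conditions that spare the electron-rich arene and the ethers and avoid base-induced enolisation of the doubly alpha-oxygenated ketone.

Step 4
Reactants: 6 3,4-dihydro-2H-pyran
Product: 8 3,4-dihydro-2H-pyran-5-carbaldehyde, via iminium salt 7 (not isolated)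
Conditions: POCl3, DMF, 0 °C; then 6, CH2Cl2, 0 °C to rt; then ice, sat. aq. NaHCO3
Reagents that add atoms: N,N-dimethylformamide CN(C)C=O (formyl carbon); water O (carbonyl oxygen, on hydrolysis)
Why: Vilsmeier–Haack formylation, in which the nucleophilic beta-carbon (C5) of the enol ether attacks the chloroiminium ion, loss of HCl gives the push–pull iminium 7, and buffered hydrolysis should release the vinylogous formate 8, as is established for glycals and other cyclic enol ethers.

Step 5
Reactants: 5 1-(2,6-dimethoxy-4-propylphenoxy)-3-methoxypropan-2-one; 8 3,4-dihydro-2H-pyran-5-carbaldehyde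
Product: 11 2-(2,6-dimethoxy-4-propylphenoxy)-4-(3-hydroxypropyl)-6-methoxyphenol (CNP0368877.0), via ring-opened keto enal 9 (not isolated), via cyclic aldol 10 (not isolated)
Conditions: KOtBu (2.5 equiv), THF/t-BuOH (5:1), Ar, 8 (1.3 equiv), slow addition of 5 at 0 °C, then 50 °C; then 1 M HCl to pH 5, 0 °C
Reagents that add atoms: none
Why: Proposed new method: the potassium enolate of 5 (at either alpha-carbon) adds to the O–CH= carbon (C6) of the vinylogous formate 8 and E1cB loss of the ring alkoxide opens the pyran to keto enal 9 (held as its delocalised dienolate), after which the second alpha-carbon, through the small equilibrium share of its own enolate, adds to the aldehyde to give cyclic aldol 10, and E1cB dehydration followed by tautomerisation of the cyclohexadienone should deliver the phenoxide of 11; the other order of events (aldol condensation at the formyl group, then 6π closure and alkoxide loss) converges on the same product. The closest known reaction types are the [3+3] phenol syntheses from ketones with two enolisable alpha-positions and sodium nitromalonaldehyde or 2-substituted vinamidinium salts, and the ring-opening domino condensations of 3-formylchromones and of 5-formyl-3,4-dihydro-2H-pyrans such as 2-C-formyl glycals with 1,3-dinucleophiles, in which the ring oxygen leaves as a hydroxyl group. Ring B is the only ring closed, by a 6-exo-trig intramolecular aldol addition whose cis-enal geometry is supplied by E/Z equilibration through the dienolate of 9. No stereocentre survives, since the sp3 centres of 9 and 10 vanish on aromatisation, which also makes the sequence irreversible. The one selectivity needed is cross-condensation over self-aldol of 5, secured by keeping the ketone dilute (slow addition into base that already holds an excess of the non-enolisable 8); orientation is not an issue because the C4H–C5–C6H unit from 8 is symmetric and the OAr/OH/OMe pattern is fixed by the ketone, and neither alpha-oxygen can be lost by beta-elimination because each sits on the enolate carbon itself.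

**Compound list**

1 | 4-allyl-2,6-dimethoxyphenol (methoxyeugenol) | C=CCc1cc(OC)c(O)c(OC)c1 | starting material
2 | 2,6-dimethoxy-4-propylphenol (4-propylsyringol) | CCCc1cc(OC)c(O)c(OC)c1 | intermediate
3 | glycidyl methyl ether, racemic | COCC1CO1 | starting material
4 | 1-(2,6-dimethoxy-4-propylphenoxy)-3-methoxypropan-2-ol, racemic | CCCc1cc(OC)c(OCC(O)COC)c(OC)c1 | intermediate
5 | 1-(2,6-dimethoxy-4-propylphenoxy)-3-methoxypropan-2-one | CCCc1cc(OC)c(OCC(=O)COC)c(OC)c1 | intermediate
6 | 3,4-dihydro-2H-pyran | C1=COCCC1 | starting material
7 | N-[(3,4-dihydro-2H-pyran-5-yl)methylidene]-N-methylmethanaminium dichlorophosphate | C[N+](C)=CC1=COCCC1.[O-]P(=O)(Cl)Cl | intermediate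
8 | 3,4-dihydro-2H-pyran-5-carbaldehyde | O=CC1=COCCC1 | intermediate
9 | 4-(2,6-dimethoxy-4-propylphenoxy)-2-(3-hydroxypropyl)-6-methoxy-5-oxohex-2-enal (E/Z mixture, present as its potassium dienolate) | CCCc1cc(OC)c(OC(C=C(C=O)CCCO)C(=O)COC)c(OC)c1 | intermediate
10 | 2-(2,6-dimethoxy-4-propylphenoxy)-5-hydroxy-4-(3-hydroxypropyl)-6-methoxycyclohex-3-en-1-one (diastereomer mixture) | CCCc1cc(OC)c(OC2C=C(CCCO)C(O)C(OC)C2=O)c(OC)c1 | intermediate
11 | 2-(2,6-dimethoxy-4-propylphenoxy)-4-(3-hydroxypropyl)-6-methoxyphenol (CNP0368877.0) | CCCc1cc(OC)c(Oc2cc(CCCO)cc(OC)c2O)c(OC)c1 | target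

**Step count**

Total: 5 steps. Longest linear sequence: 4 steps (steps 1, 2, 3 and 5); step 4 is a one-step branch.

**Steps most likely to fail**

1. Step 5 (proposed new method). Self-aldol condensation of the ketone may outrun the cross-addition, the sequence may stall at the stabilised dienolate of the ring-opened adduct without closing the ring, or the vinylogous formate may be degraded by alkoxide before it is intercepted. Fallback by known chemistry, setting out from 2 and returning at 11: commercial 5-bromovanillin (3-bromo-4-hydroxy-5-methoxybenzaldehyde) is O-benzylated (BnBr, K2CO3, DMF) to 4-(benzyloxy)-3-bromo-5-methoxybenzaldehyde F1. Ullmann diaryl ether coupling of F1 with phenol 2 (CuI, picolinic acid, K3PO4, DMSO, 90 °C) would give 4-(benzyloxy)-3-(2,6-dimethoxy-4-propylphenoxy)-5-methoxybenzaldehyde F2; the hindered coupling is the known cost of this route, which is why it is held in reserve. Horner–Wadsworth–Emmons olefination (triethyl phosphonoacetate, NaH, THF) would give ethyl (E)-3-[4-(benzyloxy)-3-(2,6-dimethoxy-4-propylphenoxy)-5-methoxyphenyl]prop-2-enoate F3. Hydrogenation over Pd/C (H2, EtOH/EtOAc) would saturate the alkene and cleave the benzyl ether to ethyl 3-[3-(2,6-dimethoxy-4-propylphenoxy)-4-hydroxy-5-methoxyphenyl]propanoate F4, and LiAlH4 in THF would reduce the ester to 11.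

2. Step 4. The acid-sensitive enol ether may oligomerise under the Vilsmeier conditions, and hydrolysis of the push–pull iminium may proceed by attack at the acetal-type ring carbon (ring opening) instead of at the iminium carbon; the small, water-miscible product may also be lost on isolation. Fallback setting out from 6 and returning at 8: Lewis-acid addition of triethyl orthoformate to the enol ether (BF3·OEt2 cat., 0 °C) would give 3-(diethoxymethyl)-2-ethoxytetrahydro-2H-pyran F5. Acid-mediated acetal hydrolysis with elimination of ethanol (aqueous formic acid or p-TsOH with heating) would then give 8 without any iminium intermediate.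

3. Step 2. Opening by the di-ortho-substituted phenoxide may be slow, letting the product alkoxide add to further epoxide (oligomerisation), with some attack at the internal epoxide carbon. Fallback setting out from 2 and returning at 4: alkylation of 2 with racemic epichlorohydrin (K2CO3, MeCN, reflux) would give 2-[(2,6-dimethoxy-4-propylphenoxy)methyl]oxirane F6. Opening of this aryl glycidyl ether at its terminal carbon with NaOMe in MeOH (60 °C) would give 4, so the methoxy group is introduced by a small, unhindered nucleophile.

**Further compounds**

F1 | step 5 | 4-(benzyloxy)-3-bromo-5-methoxybenzaldehyde | O=Cc1cc(Br)c(OCc2ccccc2)c(OC)c1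
F2 | step 5 | 4-(benzyloxy)-3-(2,6-dimethoxy-4-propylphenoxy)-5-methoxybenzaldehyde | CCCc1cc(OC)c(Oc2cc(C=O)cc(OC)c2OCc3ccccc3)c(OC)c1
F3 | step 5 | ethyl (E)-3-[4-(benzyloxy)-3-(2,6-dimethoxy-4-propylphenoxy)-5-methoxyphenyl]prop-2-enoate | CCCc1cc(OC)c(Oc2cc(/C=C/C(=O)OCC)cc(OC)c2OCc3ccccc3)c(OC)c1
F4 | step 5 | ethyl 3-[3-(2,6-dimethoxy-4-propylphenoxy)-4-hydroxy-5-methoxyphenyl]propanoate | CCCc1cc(OC)c(Oc2cc(CCC(=O)OCC)cc(OC)c2O)c(OC)c1
F5 | step 4 | 3-(diethoxymethyl)-2-ethoxytetrahydro-2H-pyran (racemic, cis/trans mixture) | CCOC(OCC)C1CCCOC1OCC
F6 | step 2 | 2-[(2,6-dimethoxy-4-propylphenoxy)methyl]oxirane (racemic) | CCCc1cc(OC)c(OCC2CO2)c(OC)c1
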